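**Assumption:** (1R,6S)-(−)-2-carene and methyl 3-oxopropanoate are purchasable. The C2 acylal is taken to be the thermodynamic (anomeric) isomer. Numbering below is plagiochilin numbering: C1/C5 are the pyran/cycloheptane fusion carbons, C2 is the acetal carbon, C6/C7 are the cyclopropane CH carbons, C10 is the spiro-epoxide carbon, and C15 is the CH2OAc carbon.

## Retrosynthetic overview
1. Plagiochilin A comes from acetylation of an amino-acetal allylic alcohol. The spiro-epoxide is made from the C10 ketone by sulfonium methylide, and the CH2OH from reduction of a vinylogous carbonate ester.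
2. The tricyclic keto-aminal ester forms in one domino Knoevenagel / intramolecular inverse-demand hetero-Diels–Alder step. This closes the cycloheptanone (C1–C5 bond) and the dihydropyran (O–C2 bond) together.
3. The two partners are a cyclopropane-tethered enaminone-aldehyde and methyl formylacetate. The enaminone-aldehyde comes from DMF-DMA and the ozonolysis product of (−)-2-carene, which supplies the cyclopropane and its absolute configuration.
4. Ring order: cyclopropane (chiral pool), then cycloheptanone and pyran together in one step, then the epoxide.

## Route

**Step 1**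
Reactants: 1 (1R,6S)-(−)-2-carene
Product: 2 (1R,3S)-2,2-dimethyl-3-(3-oxobutyl)cyclopropane-1-carbaldehyde
Conditions: O3, CH2Cl2/MeOH, −78 °C; then Me2S, −78 °C → rt
Reagents that add atoms: ozone [O-][O+]=O (Me2S is only the reductant, no atoms retained)
Why: Ozonolysis (Criegee, reductive work-up) cleaves only the trisubstituted alkene and leaves the cis-cyclopropane and both of its stereocentres untouched. The cyclopropyl aldehyde has no α-H and the work-up is neutral, so there is no aldol and no epimerisation.

**Step 2**
Reactants: 2
Product: 3 (1R,3S)-3-[(4E)-5-(dimethylamino)-3-oxopent-4-en-1-yl]-2,2-dimethylcyclopropane-1-carbaldehyde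
Conditions: DMF-DMA (1.3 equiv), toluene, 90 °C, 6 h
Reagents that add atoms: N,N-dimethylformamide dimethyl acetal, CN(C)C(OC)OC (adds =CH–NMe2)
Why: Bredereck-type enaminone formation takes place at the less hindered methyl terminus of the ketone, and the non-enolisable cyclopropyl aldehyde is untouched. The (E)-enaminone masks the ketone against aldol closure and is an electron-rich, C1-nucleophilic dienophile. No stereocentre is created.

**Step 3 (key step)**
Reactants: 3 enaminone-aldehyde; 4 methyl 3-oxopropanoate (COC(=O)CC=O)
Product: 6 tricyclic keto-aminal ester, formed via transient intermediate 5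
Conditions: 4 (1.5 equiv, added over 6 h), ethylenediammonium diacetate (10 mol %), 4 Å MS, CH2Cl2 (0.01 M), 25 → 40 °C
Reagents that add atoms: methyl 3-oxopropanoate, COC(=O)CC=O (reactant 4; loses H2O)
Why: Proposed new method: Knoevenagel condensation of the cyclopropyl aldehyde with 4 gives the strongly electrophilic 2-formylacrylate 1-oxadiene 5. The enaminone Cα (C1) adds to the β-carbon (C5), closing the cycloheptanone, and the formyl enolate oxygen closes onto the iminium carbon C2 to give the dihydropyran N,O-aminal, which is an asynchronous inverse-demand [4+2]. The closest known reaction is the Tietze domino Knoevenagel/hetero-Diels–Alder, here applied with a seven-membered tether. The (E)-enaminone puts C1–C10 and C2–N trans by suprafacial addition. The cis-cyclopropane pre-organises the tether, so the enal is attacked on the face anti to the CMe2 bridge, which sets C5 and gives the cis-fused ring junction (H1/H5 cis). C1 is epimerisable α to the ketone and settles on the cis-fused isomer. High dilution favours the intramolecular path over oligomerisation.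

**Step 4**
Reactants: 6
Product: 7 spiro-epoxide keto-aminal ester
Conditions: Me3S+ I−, NaH, DMSO/THF (1:1), 0 °C, 30 min
Reagents that add atoms: trimethylsulfonium iodide, C[S+](C)C.[I-] (adds CH2)
Why: Corey–Chaykovsky epoxidation of the C10 ketone. The sulfonium methylide adds irreversibly to the convex face, anti to the cis-fused pyran, so CH2 ends up syn to the cyclopropane bridge and the oxygen anti. This sets C10. The β-alkoxyacrylate (a poor Michael acceptor) and the aminal survive.

**Step 5**
Reactants: 7
Product: 8 spiro-epoxide amino-acetal allylic alcohol (C15 CH2OH)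
Conditions: LiAlH4 (1.5 equiv), THF, −30 → 0 °C; Rochelle salt work-up
Reagents that add atoms: none
Why: 1,2-Reduction of the vinylogous carbonate ester to the allylic alcohol, as in iridoid dihydropyran-5-carboxylate reductions. The hindered spiro-epoxide and the aminal tolerate LiAlH4 at this temperature (no Lewis acid), and no stereocentre is touched.

**Step 6**
Reactants: 8
Product: 9 plagiochilin A
Conditions: Ac2O (10 equiv), DMAP (0.2 equiv), pyridine, CH2Cl2, 0 → 40 °C
Reagents that add atoms: acetic anhydride, CC(=O)OC(C)=O (two acetyl groups)
Why: Acetylation of the primary alcohol, plus acylative C–N cleavage of the N,O-aminal. N-acetylation, loss of Me2NAc, and capture of the oxocarbenium by acetate give the acylal, a known acetolysis of α-amino ethers. Pyridine buffers the epoxide. C2 is set by anomeric control (OAc trans to C10), matching the target.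

## Compound list
| # | Name | SMILES | Role |
|---|---|---|---|
| 1 | (1R,6S)-(−)-2-Carene | CC1=C[C@@H]2[C@H](CC1)C2(C)C | starting material |
| 2 | (1R,3S)-2,2-Dimethyl-3-(3-oxobutyl)cyclopropane-1-carbaldehyde | O=C[C@@H]1[C@H](CCC(C)=O)C1(C)C | intermediate |
| 3 | Enaminone-aldehyde (E) | O=C[C@@H]1[C@H](CCC(=O)/C=C/N(C)C)C1(C)C | intermediate |
| 4 | Methyl 3-oxopropanoate | COC(=O)CC=O | starting material |
| 5 | Knoevenagel 1-oxadiene (formed in situ, not isolated; alkene E/Z unspecified) | COC(=O)C(C=O)=C[C@@H]1[C@H](CCC(=O)/C=C/N(C)C)C1(C)C | intermediate |
| 6 | Tricyclic keto-aminal ester (cis-fused pyran/cycloheptanone, cyclopropane as in target, C2–N trans to C1–C10, ring-fusion bonds anti to CMe2) | COC(=O)C1=CO[C@H](N(C)C)[C@@H]2[C@H]1[C@@H]1[C@H](CCC2=O)C1(C)C | intermediate |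
| 7 | Spiro-epoxide aminal ester (O anti to the cyclopropane bridge) | COC(=O)C1=CO[C@H](N(C)C)[C@@H]2[C@H]1[C@@H]1[C@H](CC[C@@]23CO3)C1(C)C | intermediate |
| 8 | Spiro-epoxide aminal allylic alcohol | OCC1=CO[C@H](N(C)C)[C@@H]2[C@H]1[C@@H]1[C@H](CC[C@@]23CO3)C1(C)C | intermediate |
| 9 | Plagiochilin A (1R,2R,5R,6S,7S,10S, plagiochilin numbering) | CC(=O)OCC1=CO[C@H](OC(C)=O)[C@@H]2[C@H]1[C@@H]1[C@H](CC[C@@]23CO3)C1(C)C | target |

## Totals
- Total steps: 6.
- Longest linear sequence: 6 steps, all linear.

## Three steps most likely to fail
1. **Step 3 (domino Knoevenagel / intramolecular hetero-Diels–Alder):** closing the seven-membered ring may lose out to oligomerisation, or give the wrong C5/C1 diastereomer. Fallback: form the carbocycle first. Condense enaminone and aldehyde intramolecularly (TFA) to the 2-formylcycloheptenone, then close the pyran by a Michael/hemiacetalisation [3+3] annulation with methyl 3-oxopropanoate.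
2. **Step 4 (Corey–Chaykovsky):** the base may open the β-alkoxy-ketone pyran by retro-oxa-Michael elimination, or the ylide may attack the wrong face at C10. Fallback: exchange the aminal for a methyl acetal (MeOH, PPTS) and add chloromethyllithium (ICH2Cl/MeLi·LiBr, −78 °C) as a non-basic carbenoid, then close the chlorohydrin alkoxide with mild base.
3. **Step 6 (acylative aminal exchange with the epoxide present):** the epoxide may open under acetic acid, or the aminal may not exchange. Fallback: hydrolyse the aminal to the lactol (AcOH/H2O/THF, 25 °C), then acetylate the lactol and C15 alcohol together (Ac2O, DMAP, Et3N), using DMAP/AcOH to equilibrate C2 to the anomeric acetate.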